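## Retrosynthetic overview

1. Feature: number each inner ring (B, B′) with C1 at the bridge CH2, C2 at OMe and C6 at the CH2CH2 chain. The free OH then stands on C4, and its neighbours C3 and C5 are both C–H. With that oxygen removed, C4–H is the only one of the twelve aryl C–H bonds without an ortho substituent. C2′–H, C5′–H and C6′–H of the silylated guaiacyl rings (A, A′) each adjoin the chain, OMe or OTIPS.
2. Last disconnections: first the two guaiacyl O–Si bonds (fluoride), then both C4–O bonds. The C4–O bonds are made together by twofold steric iridium C–H borylation and oxidation in the same pot on the deoxy core, so the oxygen that must stay unmethylated never has to be distinguished from OMe.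
3. The deoxy core is cut at both aryl–CH2(chain) bonds. This is a twofold B-alkyl Suzuki–Miyaura coupling of bis(2-bromo-6-methoxyphenyl)methane with the 9-BBN adduct of O-TIPS-4-vinylguaiacol.
4. The dibromide is cut at the bridge carbon into ortho-lithiated 3-bromoanisole and 2-bromo-6-methoxybenzaldehyde, followed by ionic deoxygenation of the carbinol.
5. No ring is formed, since all four benzene rings are purchased. The target is achiral, so no stereocentre has to be set.

Key step: step 5

Remark: all starting materials below are taken as catalogue chemicals, and LiN(iPr)2 is used as a purchased solution.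

## Route

Step 1
Reactants: 1 2-methoxy-4-vinylphenol; 2 chlorotriisopropylsilane
Product: 3 triisopropyl(2-methoxy-4-vinylphenoxy)silane
Conditions: imidazole, DMF, 0 °C to rt
Reagents that add atoms: chlorotriisopropylsilane 2, CC(C)[Si](Cl)(C(C)C)C(C)C
Why: Imidazole-promoted O-silylation of a phenol installs a bulky TIPS ether that should survive aqueous phosphate, the iridium catalyst and the oxidant, and that later shields guaiacyl C5′–H.

Step 2
Reactants: 4 3-bromoanisole; 5 2-bromo-6-methoxybenzaldehyde
Product: 7 bis(2-bromo-6-methoxyphenyl)methanol, via (2-bromo-6-methoxyphenyl)lithium 6 (not isolated)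
Conditions: 4 (slight excess), LiN(iPr)2 (LDA), THF, −78 °C; then 5 in THF, −78 °C; aq. NH4Cl quench at low temperature
Reagents that add atoms: none
Why: In this directed ortho-metalation, C2–H of 4 is acidified by both the flanking Br and OMe, so the amide base removes it without Br/Li exchange, and at −78 °C aryllithium 6 should last long enough to add 1,2 to the non-enolisable aldehyde 5; the carbinol carbon carries two identical aryl groups and is not a stereocentre.

Step 3
Reactants: 7 bis(2-bromo-6-methoxyphenyl)methanol
Product: 8 bis(2-bromo-6-methoxyphenyl)methane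
Conditions: Et3SiH, CF3CO2H, CH2Cl2, 0 °C to rt
Reagents that add atoms: none
Why: In this ionic hydrogenation, the acid ionises the doubly benzylic alcohol to a cation stabilised by two ortho-methoxy groups and excess Et3SiH traps it with hydride, leaving C–Br and OMe untouched.

Step 4
Reactants: 3 triisopropyl(2-methoxy-4-vinylphenoxy)silane (2.4 equiv); 9 9-borabicyclo[3.3.1]nonane (9-BBN, 2.4 equiv); 8 bis(2-bromo-6-methoxyphenyl)methane (1 equiv)
Product: 11 bis(2-methoxy-6-{2-[3-methoxy-4-(triisopropylsilyloxy)phenyl]ethyl}phenyl)methane, via B-(2-arylethyl)-9-BBN 10 (not isolated)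
Conditions: 3, 9, THF, 0 °C to rt; then 8, Pd(OAc)2, SPhos, aq. K3PO4, THF, 60 °C
Reagents that add atoms: none
Why: Anti-Markovnikov hydroboration of the styrene with 9-BBN puts boron on the terminal carbon, and the twofold B-alkyl Suzuki–Miyaura coupling (oxidative addition of zerovalent palladium into each C–Br, base-assisted alkyl transfer from boron, reductive elimination) forms both aryl–CH2 bonds, with SPhos chosen because it suits ortho-substituted bromides and disfavours β-hydride elimination.

Step 5
Reactants: 11 bis(2-methoxy-6-{2-[3-methoxy-4-(triisopropylsilyloxy)phenyl]ethyl}phenyl)methane; 12 bis(pinacolato)diboron (3 equiv)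
Product: 14 bis(4-hydroxy-2-methoxy-6-{2-[3-methoxy-4-(triisopropylsilyloxy)phenyl]ethyl}phenyl)methane, via bis(pinacol boronate) 13 (not isolated)
Conditions: [Ir(OMe)(cod)]2 (3 mol %), dtbpy (6 mol %), THF, 80 °C, sealed vessel; volatiles removed; then KHSO5 (as 2KHSO5·KHSO4·K2SO4), acetone/H2O, rt, short contact time
Reagents that add atoms: potassium peroxymonosulfate KHSO5, [K+].[O-]S(=O)(=O)OO
Why: [Ir(OMe)(cod)]2, dtbpy and 12 form the tris-boryl complex (dtbpy)Ir(Bpin)3 of trivalent iridium, which cleaves an aryl C–H bond in a crowded, sterically governed oxidative addition, releases the aryl boronate by reductive elimination and is rebuilt by 12; peroxymonosulfate then adds to each boron, the aryl group migrates from B to O with retention of position, and hydrolysis of the borate frees the phenol, so both C4–O bonds arise in one pot. The closest known reaction type is the sterically controlled iridium-catalysed C–H borylation of 1,2,3-trisubstituted arenes at their 5-position, combined with one-pot oxidation to the phenol. The step needs site selectivity among twelve aryl C–H bonds and the substrate secures it: only C4–H of rings B and B′ has two C–H neighbours, whereas C3–H and C5–H lie ortho to OMe and to the chain, and C2′–H, C5′–H and C6′–H of rings A and A′ lie ortho to chain plus OMe, to the bulky OTIPS and to the chain. The two inner rings are insulated from each other by the CH2 bridge and react independently, so excess 12 should carry the mono-boronate on to 13. No ring closes and no stereocentre forms. Methyl ethers, TIPS ethers and the benzylic CH2 groups should be inert to the catalyst at this temperature, and the brief, weakly acidic oxidation should spare the silyl ethers.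

Step 6
Reactants: 14 bis(4-hydroxy-2-methoxy-6-{2-[3-methoxy-4-(triisopropylsilyloxy)phenyl]ethyl}phenyl)methane
Product: 15 bis{4-hydroxy-2-[2-(4-hydroxy-3-methoxyphenyl)ethyl]-6-methoxyphenyl}methane (target CNP0079383.0)
Conditions: Bu4NF, AcOH, THF, 0 °C to rt, under argon
Reagents that add atoms: none
Why: In this fluoride desilylation, attack at silicon driven by the strong Si–F bond releases the two guaiacyl phenols, acetic acid keeps the electron-rich tetraphenol from standing as phenoxide, and the four methyl ethers are unaffected.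

## Compound list

1 | 2-methoxy-4-vinylphenol | C=Cc1ccc(O)c(OC)c1 | starting material
2 | chlorotriisopropylsilane | CC(C)[Si](Cl)(C(C)C)C(C)C | starting material
3 | triisopropyl(2-methoxy-4-vinylphenoxy)silane | C=Cc1ccc(O[Si](C(C)C)(C(C)C)C(C)C)c(OC)c1 | intermediate
4 | 3-bromoanisole | COc1cccc(Br)c1 | starting material
5 | 2-bromo-6-methoxybenzaldehyde | COc1cccc(Br)c1C=O | starting material
6 | (2-bromo-6-methoxyphenyl)lithium | [Li]c1c(Br)cccc1OC | intermediate
7 | bis(2-bromo-6-methoxyphenyl)methanol | COc1cccc(Br)c1C(O)c1c(Br)cccc1OC | intermediate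
8 | bis(2-bromo-6-methoxyphenyl)methane | COc1cccc(Br)c1Cc1c(Br)cccc1OC | intermediate
9 | 9-borabicyclo[3.3.1]nonane (9-BBN) | B1C2CCCC1CCC2 | starting material
10 | 9-{2-[3-methoxy-4-(triisopropylsilyloxy)phenyl]ethyl}-9-borabicyclo[3.3.1]nonane | COc1cc(CCB2C3CCCC2CCC3)ccc1O[Si](C(C)C)(C(C)C)C(C)C | intermediate
11 | bis(2-methoxy-6-{2-[3-methoxy-4-(triisopropylsilyloxy)phenyl]ethyl}phenyl)methane | COc1cccc(CCc2ccc(O[Si](C(C)C)(C(C)C)C(C)C)c(OC)c2)c1Cc1c(OC)cccc1CCc1ccc(O[Si](C(C)C)(C(C)C)C(C)C)c(OC)c1 | intermediate
12 | bis(pinacolato)diboron | CC1(C)OB(OC1(C)C)B1OC(C)(C)C(C)(C)O1 | starting material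
13 | bis(2-methoxy-4-(4,4,5,5-tetramethyl-1,3,2-dioxaborolan-2-yl)-6-{2-[3-methoxy-4-(triisopropylsilyloxy)phenyl]ethyl}phenyl)methane | COc1cc(B2OC(C)(C)C(C)(C)O2)cc(CCc2ccc(O[Si](C(C)C)(C(C)C)C(C)C)c(OC)c2)c1Cc1c(OC)cc(B2OC(C)(C)C(C)(C)O2)cc1CCc1ccc(O[Si](C(C)C)(C(C)C)C(C)C)c(OC)c1 | intermediate
14 | bis(4-hydroxy-2-methoxy-6-{2-[3-methoxy-4-(triisopropylsilyloxy)phenyl]ethyl}phenyl)methane | COc1cc(O)cc(CCc2ccc(O[Si](C(C)C)(C(C)C)C(C)C)c(OC)c2)c1Cc1c(OC)cc(O)cc1CCc1ccc(O[Si](C(C)C)(C(C)C)C(C)C)c(OC)c1 | intermediate
15 | bis{4-hydroxy-2-[2-(4-hydroxy-3-methoxyphenyl)ethyl]-6-methoxyphenyl}methane | COc1cc(CCc2cc(O)cc(OC)c2Cc2c(CCc3ccc(O)c(OC)c3)cc(O)cc2OC)ccc1O | target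

## Step count and risks

Total step count: 6. Longest linear sequence: 5 steps (4 → 7 → 8 → 11 → 14 → 15).

**Step 5 (highest risk).**
- What may go wrong:
  - The electron-rich inner rings may react slowly, so the sequence could stall after the first borylation.
  - Site selectivity could erode toward C–H bonds ortho to OMe.
  - The liberated resorcinol-type phenols could be over-oxidised.
- Fallback: the C–H oxidation is moved forward to the dibromide 8.
  - The same steric rule holds there, because only the C–H para to the bridge is unflanked.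
  - No guaiacyl ring is present yet, and the bromine-bearing rings are more electron-poor and therefore faster in C–H cleavage.
  - Setting out from 8, borylation with 12 ([Ir(OMe)(cod)]2, dtbpy, THF, 80 °C) should give bis[2-bromo-6-methoxy-4-(4,4,5,5-tetramethyl-1,3,2-dioxaborolan-2-yl)phenyl]methane F1, which can be purified.
  - Oxidation (KHSO5, acetone/H2O, rt) gives bis(2-bromo-4-hydroxy-6-methoxyphenyl)methane F2.
  - F2 is coupled as the free bis-phenol with borane 10 under the conditions of step 4, with two further equivalents of K3PO4.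
  - The fallback comes back to the route at 14.

**Step 4.**
- What may go wrong:
  - The coupling may stall after the first C–C bond next to the crowded bridge.
  - Hydrodebromination may occur.
  - β-Hydride elimination from the alkylpalladium intermediate may compete.
  - The two C–Br carbons may close reductively to a five-membered ring.
  - Base may induce loss of a TIPS group.
- Fallback: the sp3–sp2 coupling is replaced by olefin arylation followed by saturation.
  - Setting out from 8 and 3, a twofold Mizoroki–Heck reaction (Pd(OAc)2, P(o-tol)3, Et3N, DMF, 100 °C) should give bis(2-methoxy-6-{(E)-2-[3-methoxy-4-(triisopropylsilyloxy)phenyl]ethenyl}phenyl)methane F3.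
  - Hydrogenation (H2, Pd/C, EtOAc, rt) saturates both stilbene double bonds.
  - The fallback comes back to the route at 11.

**Step 2.**
- What may go wrong:
  - The ortho-bromoaryllithium may lose LiBr (aryne formation) before it meets the aldehyde.
  - Deprotonation by the amide base may be incomplete.
  - Addition to the di-ortho-substituted aldehyde may be slow.
- Fallback: the halogenated diarylmethane is given up and the chains are attached by carbonyl-directed C–H alkylation, which bypasses steps 2–4.
  - Setting out from 3, purchased 2,2′-dimethoxybenzophenone F4 is alkylated at its two free ortho C–H bonds by Murai-type anti-Markovnikov hydroarylation of the styrene ([RuCl2(p-cymene)]2, HCO2Na, P(4-CF3C6H4)3, toluene, 140 °C). This should give bis(2-methoxy-6-{2-[3-methoxy-4-(triisopropylsilyloxy)phenyl]ethyl}phenyl)methanone F5.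
  - LiAlH4 (THF, reflux) reduces the hindered ketone to bis(2-methoxy-6-{2-[3-methoxy-4-(triisopropylsilyloxy)phenyl]ethyl}phenyl)methanol F6.
  - Ionic hydrogenation (Et3SiH, CF3CO2H, CH2Cl2, 0 °C) then comes back to the route at 11.
  - This path is held in reserve because insertion of ruthenium into the ortho C–OMe bonds and branched hydroarylation can compete.

## Further compounds

F1 | step 5 | bis[2-bromo-6-methoxy-4-(4,4,5,5-tetramethyl-1,3,2-dioxaborolan-2-yl)phenyl]methane | COc1cc(B2OC(C)(C)C(C)(C)O2)cc(Br)c1Cc1c(Br)cc(B2OC(C)(C)C(C)(C)O2)cc1OC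
F2 | step 5 | bis(2-bromo-4-hydroxy-6-methoxyphenyl)methane | COc1cc(O)cc(Br)c1Cc1c(Br)cc(O)cc1OC
F3 | step 4 | bis(2-methoxy-6-{(E)-2-[3-methoxy-4-(triisopropylsilyloxy)phenyl]ethenyl}phenyl)methane | COc1cccc(/C=C/c2ccc(O[Si](C(C)C)(C(C)C)C(C)C)c(OC)c2)c1Cc1c(OC)cccc1/C=C/c1ccc(O[Si](C(C)C)(C(C)C)C(C)C)c(OC)c1
F4 | step 2 | 2,2′-dimethoxybenzophenone (purchased) | O=C(c1ccccc1OC)c1ccccc1OC
F5 | step 2 | bis(2-methoxy-6-{2-[3-methoxy-4-(triisopropylsilyloxy)phenyl]ethyl}phenyl)methanone | O=C(c1c(OC)cccc1CCc1ccc(O[Si](C(C)C)(C(C)C)C(C)C)c(OC)c1)c1c(OC)cccc1CCc1ccc(O[Si](C(C)C)(C(C)C)C(C)C)c(OC)c1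
F6 | step 2 | bis(2-methoxy-6-{2-[3-methoxy-4-(triisopropylsilyloxy)phenyl]ethyl}phenyl)methanol | OC(c1c(OC)cccc1CCc1ccc(O[Si](C(C)C)(C(C)C)C(C)C)c(OC)c1)c1c(OC)cccc1CCc1ccc(O[Si](C(C)C)(C(C)C)C(C)C)c(OC)c1
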